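**Conventions.** Atom labels are those of the target: C1 lactone C=O, C2=C3 ring enoate, C4, C5 (N–CH), C6–C8, C9 (spiro C–N), C10–C12, C13 (ring CH), C14 (CHMe), C15=C16, C17 (CHOH), C18=C19 (Cl on C19), C20, C21 (OCH2), C23 (NCH2). Descriptors quoted with these labels refer to the compound in question, so a descriptor can change when only the CIP ranking changes.

Route in numbers: 1 + 2 → 3 → 4 → (5, 6) → 7 → 8 → 9; 10 + 11 → 12 → 13; 9 + 13 → 14 → 15 → 16; 16 + 17 → 18 → 19 → 20 → 21 → 22 → 23 → 24; 25 → 26 → 27 → 28 → 29; 24 + 29 → 30 → 31 → 32 → 33 → 34 (target).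

## Analysis of the target

The target is a tetracyclic amino macrolactone. A cyclopentane (C9–C13) is spiro-fused at C9 to a piperidine (N, C5–C9); the piperidine shares N and C5 with a tetrahydropyridine that carries the C1 carboxyl on its C2=C3 bond; a 15-membered lactone runs from C13 through C14–C21 and the ester oxygen back to C1. There are five stereocentres: C5 (R), C9 (S), C13 (R), C14 (S) and C17 (R). C9, C13 and C14 are contiguous, with N and the C14 branch cis on the cyclopentane; C4 and C13 are cis on the piperidine (a 1,3-relation across nitrogen); C17 is insulated from the core by the C15=C16 bond and needs reagent control. The C15=C16 alkene is Z. The C18=C19 alkene has Cl on C19 trans to C17, so that C17 and C20 are cis, which is the geometry a six-membered ring through C17–C21 and oxygen would impose. Sensitive points are the doubly allylic C17 carbinol (ionises in acid), the vinyl chloride, the β,γ-amino enoate, the basic tertiary amine, and C14 whenever C15 is a carbonyl. The hard part is the fully substituted, nitrogen-bearing C9 next to C13, which has to be set together with C5 on the other side of nitrogen. The strategy rests on two features of the piperidine: C7 is a plain CH2 reached from N through C5–C6 and through C9–C8, and C5 is a carbinamine carbon with two three-carbon arms (C6–C8 into the piperidine, C4–C2 into the enoate ring). C8–C9 can therefore come from a ketonitrone at C9 adding across an N-homoallyl alkene, with a second, identical allyl arm on C5 kept as the handle for the enoate ring.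

## Retrosynthetic reasoning

**C1–O(C21) lactone bond.** The ester is cut last, giving seco acid 33. The cut is placed here because the primary C21 hydroxyl is the best nucleophile in the molecule and the Z alkene and the cis chloroalkene pre-bend the chain. The forward step must acylate C21–OH and not the secondary C17–OH.

**Functional adjustments at the end.** 33 comes from methyl ester 32, this from the C21 silyl ether 31, and the Z C15=C16 alkene of 31 from the alkyne of 30. An alkyne is used because it can be added as a nucleophile to C17 and then reduced with syn delivery of hydrogen.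

**C16–C17.** 30 is cut between the alkyne carbon C16 and the carbinol C17 into terminal alkyne 24 and enal 29. This is the only bond whose formation creates C17 directly. The forward reaction must control the aldehyde face by a catalyst, since the core is too far away to help.

**The chloroalkene.** Enal 29 is traced through Weinreb amide 28 and hydroxy amide 27 to chlorolactone 26 and dione 25. C17, C18, C19(Cl), C20, C21 and the oxygen map onto the six ring atoms of 26, so the required C17/C20 cis geometry is guaranteed by the ring and not by a selective addition.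

**C15–C16.** Alkyne 24 comes from aldehyde 23 by one-carbon homologation, 23 from alcohol 22 and silyl ether 21. C15 stays oxygenated until late because a C15 halide would be attacked by the tertiary amine (five-membered ammonium ring).

**C7–O.** The oxygen left at C7 by the key step is removed from 19 through thionocarbonate 20 by radical reduction. It is done after the enoate ring is closed: the nitrogen is then tertiary, so only the hydroxyl is acylated, and the reactive 1,1-disubstituted acrylate is gone.

**C2=C3 and N–C23.** 19 is opened at C2=C3 (ring-closing metathesis) to diene 18, and 18 at N–C23 to amino alcohol 16 and bromide 17. The spectator allyl group on C5 is exactly the C4–C3 unit the metathesis needs, so no extra carbon has to be brought in.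

**N–O.** 16 comes from cycloadduct 15 by reductive N–O cleavage.

**C8–C9 and O–C7 (key).** 15 is cut to nitrone 14. One step forms the quaternary C9–C8 bond, closes the piperidine and the isoxazolidine, and sets C9, C5 and C7. The forward step has to choose one face of C9 and one of two diastereotopic allyl groups, both relayed from C13/C14.

**C9=N and C5–N.** 14 is made by condensation of ketone 9 with hydroxylamine 13; 13 comes from bis-carbamate 12, made by Mitsunobu alkylation of 11 with the symmetrical dienol 10.

**Nitro to silyloxy.** 9 comes from ketal 8, alcohol 7 and nitro ketal 4, the ketal of nitro ketone 3. The nitro group is the masked C15 oxygen; the ketal keeps the ring carbonyl out of the Nef/reduction sequence.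

**C13–C14.** 3 is cut between C13 and C14 into 1 and 2. A catalytic enamine Michael addition makes both stereocentres in one step from two simple achiral materials.

## Alternatives that were turned down

**Alternative 1:** The macrocycle is cut at C15–C16 as a triple bond. In the forward sense the acyclic ester A1, with methyl-capped alkynes on C14 and C17, undergoes ring-closing alkyne metathesis to the 15-membered cycloalkyne A2 (C17 as triethylsilyl ether), which is then semi-hydrogenated and desilylated. In its favour: the Z geometry is certain and independent of ring closure, the ester is made intermolecularly, and C17 is set on a small fragment where the alkyne partner can be used in excess; on these points it is stronger than the chosen end-game. Against it: it says nothing about the azaspiro core, which holds four of the five stereocentres. Both alkynes need methyl caps, which costs extra steps on the C14 side and discards four carbons. The high-valent alkylidyne catalyst must tolerate the amine, a propargylic silyl ether and the vinyl chloride in one substrate. The ring must accommodate four collinear atoms next to the rigid tricycle. The chosen route uses the same alkyne-to-Z-alkene logic on an open chain and closes the ring by lactonisation of a pre-bent seco acid, and it spends its main risk on the core instead.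

**Alternative 2:** C9–C13 is cut. The ene-sulfonamide cyclobutanol A3 is protonated at C8; the resulting N-sulfonyl iminium ion at C9 triggers a 1,2-shift of C13 from the carbinol carbon C10, expanding the cyclobutane to the spiro cyclopentanone A4. In its favour: the quaternary centre is made by an intramolecular, stereospecific shift with retention at C13, and C5 is fixed before the key step, so no desymmetrisation is needed; here it is stronger. Against it: A4 carries a ketone at C10 next to the quaternary centre, which the target lacks and which is harder to remove than a secondary alcohol. The tosyl group on a very hindered nitrogen needs dissolving-metal cleavage. A3 needs a 2-substituted cyclobutanone already carrying the C13/C14 pair. C13 must migrate to the face of C9 that is cis to the C5 side chain, whereas additions to such iminium ions with a pseudo-axial α′-substituent generally come from the other face. The chosen route builds C9 from a plain cyclopentanone, leaves no extra oxidation on the five-membered ring and no N-protecting group.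

**Alternative 3:** N–C5 and C5–C6 are cut. The α-tertiary homoallylic amine A5 condenses with aldehyde A6; the iminium ion at C5 is attacked by the allyl terminus C6 and chloride is captured at C7, giving the 4-chloropiperidine A7. In its favour: it is convergent, C5 is set in a chair transition state, and the C7 chloride is removed in one radical step where the chosen route needs two; on that point it is stronger. Against it: A5 must already hold C9 in the right configuration, which needs its own asymmetric addition to a hindered ketimine derived from a ketone like 9. Homoallylic iminium ions of α-tertiary amines undergo cationic 2-aza-Cope allyl transfer readily, which would move the allyl group to C5 and destroy the C9 centre. The two chairs (C13 or C10 equatorial) give C5 epimers. The silyloxyethyl arm of A7 still has to be turned into the enoate ring. The chosen route forms the C9–N and C9–C8 environment and C5 in one operation from ketone 9 and delivers the allyl handle ready for metathesis.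

Key step: step 9

**Remarks on the chemistry (assumptions).**
The (R,R) enantiomer of the ProPhenol ligand in step 22 is taken to deliver the alkynyl group to the Re face of the aldehyde; if a model addition shows the opposite sense, the (S,S) ligand is used with no other change.
Dione 25 is taken as a catalogue compound.

## Steps

Step 1
Reactants: 1 cyclopentanone; 2 (E)-1-nitroprop-1-ene
Product: 3 (2R)-2-[(2R)-1-nitropropan-2-yl]cyclopentan-1-one
Conditions: (R)-N-(pyrrolidin-2-ylmethyl)trifluoromethanesulfonamide (15 mol%), excess 1, iPrOH, 0 °C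
Reagents that add atoms: none
Why: Enamine-catalysed Michael addition through the synclinal transition state: the E-enamine of 1 adds to 2 while the sulfonamide N–H holds the nitro group, so C13 and C14 are set together as the syn (2R,2′R) pair; the (R)-pyrrolidine catalyst is the mirror image of the proline-derived series that gives 2S ketones. Any anti isomer should be removed here by chromatography.

Step 2
Reactants: 3 (2R)-2-[(2R)-1-nitropropan-2-yl]cyclopentan-1-one
Product: 4 (6R)-6-[(2R)-1-nitropropan-2-yl]-1,4-dioxaspiro[4.4]nonane
Conditions: TMSOCH2CH2OTMS, TMSOTf (cat.), CH2Cl2, −78 → −20 °C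
Reagents that add atoms: 1,2-bis(trimethylsilyloxy)ethane, C[Si](C)(C)OCCO[Si](C)(C)C
Why: Noyori ketalisation under aprotic, kinetic conditions masks the ring ketone without enolising C13. The ketal is needed because the next step generates an aldehyde that must be reduced selectively.

Step 3
Reactants: 4 (6R)-6-[(2R)-1-nitropropan-2-yl]-1,4-dioxaspiro[4.4]nonane
Product: 7 (2R)-2-[(6R)-1,4-dioxaspiro[4.4]nonan-6-yl]propan-1-ol, via sodium nitronate 5 (not isolated), via ketal aldehyde 6 (not isolated)
Conditions: NaOMe, MeOH, 0 °C; O3, −78 °C; then NaBH4, −78 → 0 °C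
Reagents that add atoms: ozone, [O-][O+]=O
Why: Oxidative Nef reaction: nitronate 5 is cleaved at C=N by ozone to aldehyde 6, which is reduced in the same flask before C14 (now α to a carbonyl) can epimerise. The ketal has no acetal C–H and is inert to base and ozone.

Step 4
Reactants: 7 (2R)-2-[(6R)-1,4-dioxaspiro[4.4]nonan-6-yl]propan-1-ol
Product: 8 tert-butyl{(2R)-2-[(6R)-1,4-dioxaspiro[4.4]nonan-6-yl]propoxy}diphenylsilane
Conditions: TBDPSCl, imidazole, CH2Cl2, 0 °C → rt
Reagents that add atoms: tert-butyl(chloro)diphenylsilane, CC(C)(C)[Si](Cl)(c1ccccc1)c1ccccc1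
Why: Standard silylation of a primary alcohol. The tert-butyldiphenylsilyl group is chosen over a smaller silyl group because it has to survive ketal hydrolysis, zinc in acetic acid and the acid additive of the metathesis.

Step 5
Reactants: 8 tert-butyl{(2R)-2-[(6R)-1,4-dioxaspiro[4.4]nonan-6-yl]propoxy}diphenylsilane
Product: 9 (2R)-2-[(2R)-1-{[tert-butyl(diphenyl)silyl]oxy}propan-2-yl]cyclopentan-1-one
Conditions: PPTS (cat.), acetone/H2O, 50 °C
Reagents that add atoms: water, O
Why: Mild acid-catalysed hydrolysis of a cyclopentanone dioxolane; the silyl ether is stable and the weak acid should not enolise C13 to a significant extent.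

Step 6
Reactants: 10 hepta-1,6-dien-4-ol; 11 tert-butyl N-[(tert-butoxycarbonyl)oxy]carbamate
Product: 12 tert-butyl N-[(tert-butoxycarbonyl)oxy]-N-(hepta-1,6-dien-4-yl)carbamate
Conditions: PPh3, DIAD, THF, 0 °C → rt
Reagents that add atoms: none
Why: Mitsunobu N-alkylation of the acidic N–H of 11 by a secondary alcohol; the carbinol carbon of 10 is not stereogenic, so inversion has no consequence.

Step 7
Reactants: 12 tert-butyl N-[(tert-butoxycarbonyl)oxy]-N-(hepta-1,6-dien-4-yl)carbamate
Product: 13 N-(hepta-1,6-dien-4-yl)hydroxylamine hydrochloride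
Conditions: HCl (4 M in dioxane), rt
Reagents that add atoms: hydrogen chloride, Cl
Why: Acidolysis of both tert-butoxycarbonyl groups gives the N-alkylhydroxylamine as its stable hydrochloride; the terminal alkenes are inert to anhydrous HCl at room temperature.

Step 8
Reactants: 9 (2R)-2-[(2R)-1-{[tert-butyl(diphenyl)silyl]oxy}propan-2-yl]cyclopentan-1-one; 13 N-(hepta-1,6-dien-4-yl)hydroxylamine hydrochloride
Product: 14 (Z)-N-(hepta-1,6-dien-4-yl)-(2R)-2-[(2R)-1-{[tert-butyl(diphenyl)silyl]oxy}propan-2-yl]cyclopentan-1-imine N-oxide (nitrone, oxygen syn to C13)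
Conditions: NaOAc, MgSO4, CH2Cl2, rt → 40 °C
Reagents that add atoms: none
Why: Condensation of a ketone with an N-monosubstituted hydroxylamine under acetate buffering gives the ketonitrone. The bulky N-substituent should settle on the side of the unsubstituted C10, giving the Z isomer with oxygen syn to C13, and the temperature stays below that needed for cycloaddition.

Step 9
Reactants: 14 (Z)-nitrone of 9 with N-(hepta-1,6-dien-4-yl)
Product: 15 (5S,7R,9S,13R,14R)-6-(prop-2-en-1-yl)-2′-[(2R)-1-{[tert-butyl(diphenyl)silyl]oxy}propan-2-yl]spiro[7-oxa-1-azabicyclo[2.2.1]heptane-2,1′-cyclopentane] (allyl exo on C5, C13 on the oxygen-bridge side of spiro carbon C9, bridgehead C7)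
Conditions: toluene (0.02 M), 110 °C, sealed tube
Reagents that add atoms: none
Why: Concerted, thermally allowed suprafacial [3+2] cycloaddition of the nitrone (C9=N+–O−) to the C7=C8 alkene of one allyl arm: C9 bonds to the terminal carbon C8 and oxygen to the internal carbon C7. The closest known reaction type is the thermal intramolecular cycloaddition of N-(but-3-enyl) nitrones to 7-oxa-1-azabicyclo[2.2.1]heptanes. The piperidine (N, C5–C9) closes in the bridged mode through C8–C9 with both alkene carbons inside the new six-membered ring, and the isoxazolidine (N, O, C7, C8, C9) closes through O–C7, which also completes the five-membered N–C5–C6–C7–O bridge; the fused mode would need an azetidine and cannot compete. C9 is set by approach of C8 to the face of the cyclopentylidene opposite the C14 branch, which allylic strain with the syn nitrone oxygen holds pseudo-axial over the other face; this places N cis to the branch. C5 is set by the choice between the two allyl groups: the one that reacts leaves C5–H endo, pointing at C10, and the spectator allyl exo, because an endo allyl would clash with C10 across nitrogen. C7 follows from the geometry of the bicycle and is removed later. The step needs the Z nitrone (oxygen syn to C13), which the bulky N-substituent favours, and an intact C13 centre, which the neutral, base-free medium protects.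

Step 10
Reactants: 15 spiro cycloadduct
Product: 16 (1R,5S,7S,9R)-1-[(2R)-1-{[tert-butyl(diphenyl)silyl]oxy}propan-2-yl]-7-(prop-2-en-1-yl)-6-azaspiro[4.5]decan-9-ol
Conditions: Zn dust, AcOH/THF/H2O, 50 °C
Reagents that add atoms: none
Why: Reductive cleavage of the strained isoxazolidine N–O bond by zinc in acetic acid, the standard unmasking of nitrone cycloadducts to 1,3-amino alcohols. The terminal alkene and the silyl ether are untouched and no stereocentre is affected.

Step 11
Reactants: 16 amino alcohol; 17 methyl 2-(bromomethyl)prop-2-enoate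
Product: 18 methyl 2-{[(1R,5S,7S,9R)-1-[(2R)-1-{[tert-butyl(diphenyl)silyl]oxy}propan-2-yl]-9-hydroxy-7-(prop-2-en-1-yl)-6-azaspiro[4.5]decan-6-yl]methyl}prop-2-enoate
Conditions: K2CO3, MeCN, 50 °C
Reagents that add atoms: none
Why: N-alkylation of the hindered secondary amine by a 2-(bromomethyl)acrylate, which can react at its unhindered terminal carbon (SN2′) and so tolerates the congested nitrogen. The amine is far more nucleophilic than the C7 hydroxyl.

Step 12
Reactants: 18 N-(2-methoxycarbonylallyl) amino alcohol
Product: 19 methyl ester of the 7-hydroxy spiro dehydroquinolizidine acid (rings: N/C5–C9 piperidine, N/C23/C2=C3/C4/C5 tetrahydropyridine, C9–C13 cyclopentane; C15–OTBDPS; 5S,7R,9S,13R,14R)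
Conditions: Grubbs II (10 mol%), CSA (1.1 equiv), CH2Cl2, 40 °C; NaHCO3 work-up
Reagents that add atoms: none
Why: Ring-closing metathesis between the terminal C5 allyl group and the 1,1-disubstituted acrylate closes the six-membered enoate ring (C2=C3) with loss of ethene. Protonation of the tertiary amine keeps it from deactivating the ruthenium carbene.

Step 13
Reactants: 19 7-hydroxy dehydroquinolizidine ester
Product: 20 O-phenyl thionocarbonate of 19 at C7–O (5S,7R,9S,13R,14R)
Conditions: PhOC(S)Cl, pyridine, DMAP (cat.), CH2Cl2, rt
Reagents that add atoms: O-phenyl chlorothionoformate, S=C(Cl)Oc1ccccc1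
Why: Acylation of the unhindered equatorial C7 hydroxyl gives the thionocarbonate needed for Barton–McCombie deoxygenation; the tertiary amine is too hindered to be acylated irreversibly.

Step 14
Reactants: 20 C7 thionocarbonate
Product: 21 methyl ester of the spiro dehydroquinolizidine acid with C15–OTBDPS (5R,9S,13R,14R)
Conditions: Bu3SnH, AIBN (cat.), toluene, 100 °C
Reagents that add atoms: none
Why: Barton–McCombie radical deoxygenation removes the C7 oxygen and with it the C7 stereocentre. The secondary C7 radical should be reduced by the stannane faster than it can add to the enoate, since addition to C3 would need C4 axial and 1,3-diaxial to C13.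

Step 15
Reactants: 21 silyl ether
Product: 22 primary alcohol at C15 (5R,9S,13R,14R)
Conditions: HF·pyridine, THF/pyridine, rt
Reagents that add atoms: none
Why: Fluoride cleavage of the primary silyl ether under non-basic conditions leaves the methyl enoate alone.

Step 16
Reactants: 22 C15 alcohol
Product: 23 C15 aldehyde (5R,9S,13R,14R)
Conditions: Dess–Martin periodinane, pyridine, CH2Cl2, 0 °C
Reagents that add atoms: none
Why: Dess–Martin oxidation of a primary alcohol under buffered conditions; the aldehyde is used at once because C14 is now α to a carbonyl.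

Step 17
Reactants: 23 C15 aldehyde
Product: 24 terminal alkyne C15≡C16 (5R,9S,13R,14R)
Conditions: dimethyl (1-diazo-2-oxopropyl)phosphonate, K2CO3, MeOH, 0 °C → rt
Reagents that add atoms: dimethyl (1-diazo-2-oxopropyl)phosphonate, CC(=O)C(=[N+]=[N-])P(=O)(OC)OC
Why: Ohira–Bestmann (Seyferth–Gilbert) homologation converts the aldehyde into the terminal alkyne and adds C16. Methanol/carbonate matches the methyl ester and is mild enough for an α-branched aldehyde at 0 °C.

Step 18
Reactants: 25 dihydro-2H-pyran-2,4(3H)-dione
Product: 26 4-chloro-5,6-dihydro-2H-pyran-2-one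
Conditions: (COCl)2, DMF (cat.), CH2Cl2, 0 °C → rt
Reagents that add atoms: oxalyl chloride, ClC(=O)C(=O)Cl
Why: Vilsmeier-type conversion of a cyclic 1,3-dicarbonyl (vinylogous acid) into the β-chloro enoate. The ring fixes the C17/C20 cis relation of the chloroalkene that the target requires.

Step 19
Reactants: 26 4-chloro-5,6-dihydro-2H-pyran-2-one
Product: 27 (2E)-3-chloro-5-hydroxy-N-methoxy-N-methylpent-2-enamide
Conditions: MeNH(OMe)·HCl, Me3Al, CH2Cl2, 0 °C
Reagents that add atoms: N,O-dimethylhydroxylamine hydrochloride, CNOC.Cl
Why: Weinreb aminolysis of the lactone by an aluminium amide opens the ring at the acyl–oxygen bond without touching the double-bond geometry and frees the C21 hydroxyl.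

Step 20
Reactants: 27 hydroxy Weinreb amide
Product: 28 (2E)-5-[(tert-butyldimethylsilyl)oxy]-3-chloro-N-methoxy-N-methylpent-2-enamide
Conditions: TBSCl, imidazole, CH2Cl2, 0 °C → rt
Reagents that add atoms: tert-butyl(chloro)dimethylsilane, CC(C)(C)[Si](C)(C)Cl
Why: Immediate silylation of the primary hydroxyl prevents relactonisation of the cis-configured hydroxy amide.

Step 21
Reactants: 28 silyloxy Weinreb amide
Product: 29 (2E)-5-[(tert-butyldimethylsilyl)oxy]-3-chloropent-2-enal (CHO cis to C20, Cl trans to CHO)
Conditions: DIBAL-H, THF, −78 °C; Rochelle salt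
Reagents that add atoms: none
Why: DIBAL reduction of a Weinreb amide stops at the aldehyde through the chelated tetrahedral intermediate; low temperature and neutral work-up guard the enal geometry, and 29 is used directly.

Step 22
Reactants: 24 terminal alkyne; 29 (2E)-5-[(tert-butyldimethylsilyl)oxy]-3-chloropent-2-enal
Product: 30 propargylic alcohol C15≡C16–C17H(OH)–C18=C19(Cl)–C20–C21–OTBS on the core methyl ester (5R,9S,13R,14R,17S)
Conditions: Me2Zn, (R,R)-ProPhenol (20 mol%), Ph3P=O (40 mol%), toluene, 0 °C
Reagents that add atoms: none
Why: Catalytic enantioselective addition of an alkynylzinc (dinuclear zinc ProPhenol type) to an α,β-unsaturated aldehyde forms C16–C17. The ligand must direct the alkynyl group to the Re face of the aldehyde, which gives 17S in 30 (the same centre is 17R once the alkyne is reduced, because the CIP order of C16 and C18 inverts). The ester and the hindered amine tolerate the organozinc.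

Step 23
Reactants: 30 propargylic alcohol
Product: 31 (15Z)-dienol with C21–OTBS on the core methyl ester (5R,9S,13R,14S,17R)
Conditions: H2 (1 atm), Lindlar catalyst, quinoline, EtOAc, rt
Reagents that add atoms: none
Why: Lindlar semi-hydrogenation adds hydrogen syn to the disubstituted alkyne and gives the Z alkene; the poisoned catalyst should leave the vinyl chloride and the trisubstituted enoate alone.

Step 24
Reactants: 31 C21 silyl ether
Product: 32 C17,C21-diol methyl ester (5R,9S,13R,14S,17R; 15Z)
Conditions: TBAF, AcOH, THF, 0 °C → rt
Reagents that add atoms: none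
Why: Buffered fluoride removes the primary silyl ether without exposing the doubly allylic C17 carbinol to acid or the ester to strong base.

Step 25
Reactants: 32 diol methyl ester
Product: 33 seco acid (C1 carboxylic acid, C17–OH, C21–OH; 5R,9S,13R,14S,17R; 15Z)
Conditions: LiOH, THF/MeOH/H2O, rt; then AcOH to pH 6
Reagents that add atoms: lithium hydroxide, [Li+].[OH-]
Why: Saponification of the methyl ester; the vinyl chloride and the allylic alcohols are stable to hydroxide at room temperature, and neutralisation to the isoelectric point gives the amino acid.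

Step 26
Reactants: 33 seco acid
Product: 34 target macrolactone CNP0129639.4 (5R,9S,13R,14S,17R; 15Z; Cl on C19 trans to C17)
Conditions: MNBA, DMAP, CH2Cl2 (1 mM), rt, slow addition
Reagents that add atoms: none
Why: Shiina macrolactonisation: the mixed anhydride formed under high dilution is attacked by the primary C21 hydroxyl and closes the 15-membered ring. The secondary, doubly allylic C17 hydroxyl would have to close an 11-membered ring containing the Z alkene and should not compete.

## Compound list

1 | cyclopentanone | O=C1CCCC1 | starting material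
2 | (E)-1-nitroprop-1-ene | C/C=C/[N+](=O)[O-] | starting material
3 | (2R)-2-[(2R)-1-nitropropan-2-yl]cyclopentan-1-one | O=C1CCC[C@@H]1[C@@H](C)C[N+](=O)[O-] | intermediate
4 | (6R)-6-[(2R)-1-nitropropan-2-yl]-1,4-dioxaspiro[4.4]nonane | C1COC2(O1)CCC[C@@H]2[C@@H](C)C[N+](=O)[O-] | intermediate
5 | sodium nitronate of 4 (aci-nitro sodium salt, not isolated) | C1COC2(O1)CCC[C@@H]2[C@@H](C)C=[N+]([O-])[O-].[Na+] | intermediate
6 | (2R)-2-[(6R)-1,4-dioxaspiro[4.4]nonan-6-yl]propanal (not isolated) | C1COC2(O1)CCC[C@@H]2[C@@H](C)C=O | intermediate
7 | (2R)-2-[(6R)-1,4-dioxaspiro[4.4]nonan-6-yl]propan-1-ol | C1COC2(O1)CCC[C@@H]2[C@@H](C)CO | intermediate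
8 | tert-butyl{(2R)-2-[(6R)-1,4-dioxaspiro[4.4]nonan-6-yl]propoxy}diphenylsilane | C1COC2(O1)CCC[C@@H]2[C@@H](C)CO[Si](c1ccccc1)(c1ccccc1)C(C)(C)C | intermediate
9 | (2R)-2-[(2R)-1-{[tert-butyl(diphenyl)silyl]oxy}propan-2-yl]cyclopentan-1-one | O=C1CCC[C@@H]1[C@@H](C)CO[Si](c1ccccc1)(c1ccccc1)C(C)(C)C | intermediate
10 | hepta-1,6-dien-4-ol | C=CCC(O)CC=C | starting material
11 | tert-butyl N-[(tert-butoxycarbonyl)oxy]carbamate | CC(C)(C)OC(=O)NOC(=O)OC(C)(C)C | starting material
12 | tert-butyl N-[(tert-butoxycarbonyl)oxy]-N-(hepta-1,6-dien-4-yl)carbamate | C=CCC(CC=C)N(OC(=O)OC(C)(C)C)C(=O)OC(C)(C)C | intermediate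
13 | N-(hepta-1,6-dien-4-yl)hydroxylamine hydrochloride | C=CCC(CC=C)NO.Cl | intermediate
14 | (Z)-N-(hepta-1,6-dien-4-yl) nitrone of 9, oxygen syn to C13 (13R,14R) | [O-]/[N+](C(CC=C)CC=C)=C1/CCC[C@@H]1[C@@H](C)CO[Si](c1ccccc1)(c1ccccc1)C(C)(C)C | intermediate
15 | spiro 7-oxa-1-azabicyclo[2.2.1]heptane cycloadduct, exo allyl on C5 (5S,7R,9S,13R,14R) | C=CC[C@H]3C[C@@H]5C[C@]4(CCC[C@@H]4[C@@H](C)CO[Si](c1ccccc1)(c1ccccc1)C(C)(C)C)N3O5 | intermediate
16 | (1R,5S,7S,9R)-1-[(2R)-1-{[tert-butyl(diphenyl)silyl]oxy}propan-2-yl]-7-(prop-2-en-1-yl)-6-azaspiro[4.5]decan-9-ol | C=CC[C@H]3C[C@@H](O)C[C@]4(CCC[C@@H]4[C@@H](C)CO[Si](c1ccccc1)(c1ccccc1)C(C)(C)C)N3 | intermediate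
17 | methyl 2-(bromomethyl)prop-2-enoate | C=C(CBr)C(=O)OC | starting material
18 | N-(2-methoxycarbonylprop-2-en-1-yl) derivative of 16 | C=CC[C@H]3C[C@@H](O)C[C@]4(CCC[C@@H]4[C@@H](C)CO[Si](c1ccccc1)(c1ccccc1)C(C)(C)C)N3CC(=C)C(=O)OC | intermediate
19 | 7-hydroxy spiro dehydroquinolizidine methyl ester, C15–OTBDPS (5S,7R,9S,13R,14R) | COC(=O)C2=CC[C@H]3C[C@@H](O)C[C@]4(CCC[C@@H]4[C@@H](C)CO[Si](c1ccccc1)(c1ccccc1)C(C)(C)C)N3C2 | intermediate
20 | C7 O-phenyl thionocarbonate of 19 | COC(=O)C2=CC[C@H]3C[C@@H](OC(=S)Oc5ccccc5)C[C@]4(CCC[C@@H]4[C@@H](C)CO[Si](c1ccccc1)(c1ccccc1)C(C)(C)C)N3C2 | intermediate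
21 | spiro dehydroquinolizidine methyl ester, C15–OTBDPS (5R,9S,13R,14R) | COC(=O)C2=CC[C@H]3CCC[C@]4(CCC[C@@H]4[C@@H](C)CO[Si](c1ccccc1)(c1ccccc1)C(C)(C)C)N3C2 | intermediate
22 | C15 primary alcohol (5R,9S,13R,14R) | COC(=O)C2=CC[C@H]3CCC[C@]4(CCC[C@@H]4[C@@H](C)CO)N3C2 | intermediate
23 | C15 aldehyde (5R,9S,13R,14R) | COC(=O)C2=CC[C@H]3CCC[C@]4(CCC[C@@H]4[C@@H](C)C=O)N3C2 | intermediate
24 | C15≡C16 terminal alkyne (5R,9S,13R,14R) | COC(=O)C2=CC[C@H]3CCC[C@]4(CCC[C@@H]4[C@@H](C)C#C)N3C2 | intermediate
25 | dihydro-2H-pyran-2,4(3H)-dione | O=C1CC(=O)CCO1 | starting material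
26 | 4-chloro-5,6-dihydro-2H-pyran-2-one | O=C1C=C(Cl)CCO1 | intermediate
27 | (2E)-3-chloro-5-hydroxy-N-methoxy-N-methylpent-2-enamide | CON(C)C(=O)/C=C(/Cl)CCO | intermediate
28 | (2E)-5-[(tert-butyldimethylsilyl)oxy]-3-chloro-N-methoxy-N-methylpent-2-enamide | CON(C)C(=O)/C=C(/Cl)CCO[Si](C)(C)C(C)(C)C | intermediate
29 | (2E)-5-[(tert-butyldimethylsilyl)oxy]-3-chloropent-2-enal | O=C/C=C(/Cl)CCO[Si](C)(C)C(C)(C)C | intermediate
30 | propargylic alcohol, C21–OTBS, methyl ester (5R,9S,13R,14R,17S) | COC(=O)C2=CC[C@H]3CCC[C@]4(CCC[C@@H]4[C@@H](C)C#C[C@@H](O)/C=C(/Cl)CCO[Si](C)(C)C(C)(C)C)N3C2 | intermediate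
31 | (15Z)-dienol, C21–OTBS, methyl ester (5R,9S,13R,14S,17R) | COC(=O)C2=CC[C@H]3CCC[C@]4(CCC[C@@H]4[C@@H](C)/C=C\[C@@H](O)/C=C(/Cl)CCO[Si](C)(C)C(C)(C)C)N3C2 | intermediate
32 | C17,C21-diol methyl ester (5R,9S,13R,14S,17R) | COC(=O)C2=CC[C@H]3CCC[C@]4(CCC[C@@H]4[C@@H](C)/C=C\[C@@H](O)/C=C(/Cl)CCO)N3C2 | intermediate
33 | seco acid (5R,9S,13R,14S,17R) | OC(=O)C2=CC[C@H]3CCC[C@]4(CCC[C@@H]4[C@@H](C)/C=C\[C@@H](O)/C=C(/Cl)CCO)N3C2 | intermediate
34 | CNP0129639.4, 15-membered macrolactone (5R,9S,13R,14S,17R; 15Z) | C[C@H]1/C=C\[C@@H](O)/C=C(/Cl)CCOC(=O)C2=CC[C@H]3CCC[C@]4(CCC[C@H]14)N3C2 | target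

## Step count and least certain steps

Total: 26 steps. Longest linear sequence: 20 steps (steps 1–5, 8–17, 22–26); the hydroxylamine (steps 6–7) and the enal (steps 18–21) are side branches.

**Step 9 (key step).** Three things can go wrong:
- Incomplete discrimination between the two allyl groups or between the two faces of C9, which gives diastereomers at C5 or C9.
- A [3,3] 2-aza-Cope shift of the N-homoallyl nitrone that moves an allyl group from C5 to C9 before cycloaddition; this leads to the same constitution but sets C9 without the facial bias relied on.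
- Thermal nitrone/N-hydroxyenamine tautomerism that epimerises C13.

The fallback replaces desymmetrisation by a non-symmetric, enantiopure hydroxylamine with a single alkene, whose C5 configuration reinforces the facial preference (matched case). It sets out from 9 and comes back at 15. Commercial 3-[(tert-butyldimethylsilyl)oxy]propanal is allylated enantioselectively (Brown- or Krische-type, reagent antipode chosen for the S alcohol) to (3S)-1-[(tert-butyldimethylsilyl)oxy]hex-5-en-3-ol F1. Mitsunobu reaction with 11, with inversion, gives tert-butyl N-[(tert-butoxycarbonyl)oxy]-N-[(3R)-1-[(tert-butyldimethylsilyl)oxy]hex-5-en-3-yl]carbamate F2. HCl in methanol removes both carbamates and the silyl ether to give (3R)-3-(hydroxyamino)hex-5-en-1-ol hydrochloride F3. Condensation with 9 as in step 8 gives the hydroxyethyl nitrone F4, and heating gives the hydroxyethyl cycloadduct F5. Dess–Martin oxidation gives the cycloadduct aldehyde F6, and Wittig methylenation turns its CH2CHO arm into the allyl group of 15.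

**Step 1.** Diastereo- and enantiocontrol may be insufficient, because five-ring enamines are flatter and less selective than six-ring ones and the aliphatic nitroalkene 2 is less reactive and polymerises easily. The fallback uses a stoichiometric chiral enamine; it sets out from 1 and 2 and comes back at 3. Compound 1 is condensed with (R)-2-(methoxymethyl)pyrrolidine to the enamine (2R)-1-(cyclopent-1-en-1-yl)-2-(methoxymethyl)pyrrolidine F7, which adds to 2 in ether at low temperature; two-phase acidic hydrolysis gives 3 and returns the auxiliary. The antipode of the auxiliary is used if a model shows the opposite sense.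

**Step 8.** Condensation of the hindered α-branched ketone with a secondary-alkyl hydroxylamine may be slow, and buffer-mediated enolisation can then erode C13. The fallback changes the bond-forming mechanism; it sets out from 13 and 9 and comes back at 14. Compound 13 is silylated (chlorotrimethylsilane, triethylamine) to N-(hepta-1,6-dien-4-yl)-N,O-bis(trimethylsilyl)hydroxylamine F8, which adds to the carbonyl of 9 under aprotic conditions and loses siloxane in a Peterson-type elimination to give 14 without a protic acid–base medium.

**Step 22.** Facial control in the alkynyl transfer may be low, and the β-chloro enal 29 can isomerise by reversible conjugate addition of chloride or Lewis bases. The fallback sets the centre by reduction instead of addition; it sets out from 24 and 29 and comes back at 30. The two are joined without chiral ligand (alkynylzinc from dimethylzinc) to give 30 mixed with its C17 epimer F9. Dess–Martin oxidation converts both into the ynone F10. CBS reduction with the (S)-oxazaborolidine and catecholborane at low temperature, in which the alkynyl group acts as the small substituent, returns 30.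

**Step 26.** The free C17 hydroxyl may be acylated (11-membered lactone or oligomers), or activation of the zwitterionic amino acid may be sluggish. The fallback protects C17; it sets out from 31 and comes back at 34. Silylation of 31 (TBS triflate, 2,6-lutidine) gives the bis-silyl ether F11, and saponification gives the bis-silyl acid F12. Buffered HF·pyridine removes only the primary silyl ether to give the C17-silylated hydroxy acid F13. Macrolactonisation as in step 26 gives the C17-silylated macrolactone F14, and HF·pyridine then gives 34.

## Further compounds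

F1 | step 9 | (3S)-1-[(tert-butyldimethylsilyl)oxy]hex-5-en-3-ol | C=CC[C@H](O)CCO[Si](C)(C)C(C)(C)C
F2 | step 9 | tert-butyl N-[(tert-butoxycarbonyl)oxy]-N-[(3R)-1-[(tert-butyldimethylsilyl)oxy]hex-5-en-3-yl]carbamate | C=CC[C@H](CCO[Si](C)(C)C(C)(C)C)N(OC(=O)OC(C)(C)C)C(=O)OC(C)(C)C
F3 | step 9 | (3R)-3-(hydroxyamino)hex-5-en-1-ol hydrochloride | C=CC[C@H](CCO)NO.Cl
F4 | step 9 | (Z)-nitrone of 9 with N-[(3R)-1-hydroxyhex-5-en-3-yl] | [O-]/[N+]([C@H](CC=C)CCO)=C1/CCC[C@@H]1[C@@H](C)CO[Si](c1ccccc1)(c1ccccc1)C(C)(C)C
F5 | step 9 | cycloadduct with exo 2-hydroxyethyl on C5 | OCC[C@H]3C[C@@H]5C[C@]4(CCC[C@@H]4[C@@H](C)CO[Si](c1ccccc1)(c1ccccc1)C(C)(C)C)N3O5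
F6 | step 9 | cycloadduct with exo 2-oxoethyl on C5 | O=CC[C@H]3C[C@@H]5C[C@]4(CCC[C@@H]4[C@@H](C)CO[Si](c1ccccc1)(c1ccccc1)C(C)(C)C)N3O5
F7 | step 1 | (2R)-1-(cyclopent-1-en-1-yl)-2-(methoxymethyl)pyrrolidine | COC[C@H]1CCCN1C1=CCCC1
F8 | step 8 | N-(hepta-1,6-dien-4-yl)-N,O-bis(trimethylsilyl)hydroxylamine | C=CCC(CC=C)N(O[Si](C)(C)C)[Si](C)(C)C
F9 | step 22 | C17 epimer of 30 | COC(=O)C2=CC[C@H]3CCC[C@]4(CCC[C@@H]4[C@@H](C)C#C[C@H](O)/C=C(/Cl)CCO[Si](C)(C)C(C)(C)C)N3C2
F10 | step 22 | C17 ynone | COC(=O)C2=CC[C@H]3CCC[C@]4(CCC[C@@H]4[C@@H](C)C#CC(=O)/C=C(/Cl)CCO[Si](C)(C)C(C)(C)C)N3C2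
F11 | step 26 | C17,C21-bis(tert-butyldimethylsilyl) ether of 32 | COC(=O)C2=CC[C@H]3CCC[C@]4(CCC[C@@H]4[C@@H](C)/C=C\[C@@H](O[Si](C)(C)C(C)(C)C)/C=C(/Cl)CCO[Si](C)(C)C(C)(C)C)N3C2
F12 | step 26 | bis-silyl carboxylic acid | OC(=O)C2=CC[C@H]3CCC[C@]4(CCC[C@@H]4[C@@H](C)/C=C\[C@@H](O[Si](C)(C)C(C)(C)C)/C=C(/Cl)CCO[Si](C)(C)C(C)(C)C)N3C2
F13 | step 26 | C17-silylated seco acid with free C21–OH | OC(=O)C2=CC[C@H]3CCC[C@]4(CCC[C@@H]4[C@@H](C)/C=C\[C@@H](O[Si](C)(C)C(C)(C)C)/C=C(/Cl)CCO)N3C2
F14 | step 26 | C17 tert-butyldimethylsilyl ether of 34 | C[C@H]1/C=C\[C@@H](O[Si](C)(C)C(C)(C)C)/C=C(/Cl)CCOC(=O)C2=CC[C@H]3CCC[C@]4(CCC[C@H]14)N3C2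
A1 | alternative 1 | acyclic ester with methyl-capped alkynes on C14 and C17, C17 triethylsilyl ether | CC#C[C@@H](O[Si](CC)(CC)CC)/C=C(/Cl)CCOC(=O)C2=CC[C@H]3CCC[C@]4(CCC[C@@H]4[C@@H](C)C#CC)N3C2
A2 | alternative 1 | 15-membered cycloalkyne, C17 triethylsilyl ether | C[C@H]1C#C[C@@H](O[Si](CC)(CC)CC)/C=C(/Cl)CCOC(=O)C2=CC[C@H]3CCC[C@]4(CCC[C@H]14)N3C2
A3 | alternative 2 | N-tosyl ene-sulfonamide carrying the 1-hydroxycyclobutyl group on C9 (carbinol configuration open, lost in the shift) | Cc1ccc(cc1)S(=O)(=O)N1[C@@H](CCO[Si](C(C)C)(C(C)C)C(C)C)CCC=C1C2(O)CC[C@@H]2[C@@H](C)COCc3ccccc3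
A4 | alternative 2 | N-tosyl 1-azaspiro[4.5]decane with ketone at C10 | Cc1ccc(cc1)S(=O)(=O)N1[C@@H](CCO[Si](C(C)C)(C(C)C)C(C)C)CCC[C@]13C(=O)CC[C@@H]3[C@@H](C)COCc4ccccc4
A5 | alternative 3 | 1-allyl-2-substituted cyclopentan-1-amine (C9 amine) | C=CC[C@@]1(N)CCC[C@@H]1[C@@H](C)COCc2ccccc2
A6 | alternative 3 | 3-[(triisopropylsilyl)oxy]propanal | O=CCCO[Si](C(C)C)(C(C)C)C(C)C
A7 | alternative 3 | 4-chloro spiro-piperidine (chloride on C7) | CC(C)[Si](C(C)C)(C(C)C)OCC[C@H]3C[C@@H](Cl)C[C@]4(CCC[C@@H]4[C@@H](C)COCc5ccccc5)N3
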